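The route rests on disconnecting the C6–C7 bond between the two quaternary carbons of ring B. The feature exploited is the γ,δ-unsaturated acid built into that ring: carboxyl carbon, C7, C6 and the C5=C4 olefin. Read backwards as an ester-enolate Claisen shift, it leads to a δ-lactone (ring oxygen on C4, carbonyl on C7) whose C4 also carries a methyl group and an E-configured C5=C6 arm ending in a dimethyl acetal (C1'); ring A is still open as a vinyl and a 1-ethylvinyl group. In one operation the silyl ketene acetal of this lactone, forced into a boat, forms C6–C7, closes ring B, sets both quaternary centres and releases the carboxyl group.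

Key step: step 12

Atom labels: the tetrahydroindene numbering of the target (ring A: C1, C2, C3, C3a, C7a; ring B: C3a, C4, C5, C6, C7, C7a; C1' is the side-chain carbon on C6) is used for all intermediates.
Assumption: the (4S,5S) enantiomer of the boron controller in step 2 is taken to induce the (2R,3R) acid; should the sense of induction be the reverse, the (4R,5R) reagent is used and nothing else changes.
Remark: lactone 24 is written as the C7 epimer with methyl trans to the C7a substituent; the other epimer is carried along and converges in step 12.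

Step 1
Reactants: 1 (E)-but-2-en-1-ol; 2 but-3-enoic acid
Product: 3 (E)-but-2-enyl but-3-enoate
Conditions: N,N'-dicyclohexylcarbodiimide, DMAP (5 mol%), CH2Cl2, 0 °C
Reagents that add atoms: none
Why: Steglich esterification, in which the carbodiimide activates the acid and a catalytic amount of DMAP at 0 °C transfers the acyl group before the β,γ-double bond can move into conjugation; no stereocentre is formed.

Step 2
Reactants: 3 (E)-but-2-enyl but-3-enoate
Product: 6 (2R,3R)-2-ethenyl-3-methylpent-4-enoic acid, via boron dienolate 4 (not isolated), via acyloxyborane 5 (not isolated)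
Conditions: (4S,5S)-2-bromo-1,3-bis{[3,5-bis(trifluoromethyl)phenyl]sulfonyl}-4,5-diphenyl-1,3,2-diazaborolidine (1.1 equiv), Et3N, toluene–hexane, −78 → −20 °C; aqueous work-up
Reagents that add atoms: none
Why: Enantioselective boron-enolate Ireland–Claisen rearrangement, in which the bromoborane and Et3N in the non-polar medium should give the E(O) boron dienolate (vinyl trans to O–B) that rearranges through a chair with the E-crotyl unit to the anti acid, while the C2-symmetric bis-sulfonamide on boron selects the enolate face and so fixes C3 and C3a as (2R,3R).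

Step 3
Reactants: 6 (2R,3R)-2-ethenyl-3-methylpent-4-enoic acid
Product: 7 (2R,3R)-2-ethenyl-N-methoxy-N,3-dimethylpent-4-enamide
Conditions: 1,1'-carbonyldiimidazole, CH2Cl2, 0 → 23 °C; then MeNH(OMe)·HCl, 23 °C
Reagents that add atoms: N,O-dimethylhydroxylamine hydrochloride, SMILES CNOC.Cl
Why: Amide formation through the acyl imidazole (Weinreb amide synthesis) under near-neutral conditions, which should leave the allylic α-stereocentre and the β,γ-olefin untouched.

Step 4
Reactants: 7 (2R,3R)-2-ethenyl-N-methoxy-N,3-dimethylpent-4-enamide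
Product: 8 (3R,4R)-3-ethenyl-4-methylhex-5-en-2-one
Conditions: MeMgBr, THF, −20 → 0 °C; pH 7 phosphate buffer, 0 °C
Reagents that add atoms: methylmagnesium bromide, SMILES C[Mg]Br
Why: Weinreb ketone synthesis, in which the magnesium-chelated tetrahedral adduct survives until the cold neutral quench, so that only one methyl group adds and the epimerisable α-centre of the β,γ-unsaturated ketone never meets base; the crude ketone is used at once.

Step 5
Reactants: 9 prop-2-yn-1-ol
Product: 11 (E)-3-iodo-2-methylprop-2-en-1-ol, via alkenylalane 10 (not isolated)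
Conditions: Me3Al (3 equiv), Cp2ZrCl2 (25 mol%), CH2Cl2, 0 → 23 °C; then iodine, THF, −30 → 0 °C
Reagents that add atoms: trimethylaluminium, SMILES C[Al](C)C; iodine, SMILES [I][I]
Why: Zirconium-catalysed carboalumination (Negishi) adds methyl and aluminium syn across the alkyne with methyl on the internal carbon, and iodinolysis of the C–Al bond with retention gives the E iodide (iodine cis to methyl).

Step 6
Reactants: 11 (E)-3-iodo-2-methylprop-2-en-1-ol
Product: 12 (E)-3-iodo-2-methylprop-2-enal
Conditions: MnO2 (excess), CH2Cl2, 23 °C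
Reagents that add atoms: none
Why: Allylic oxidation with MnO2, which is selective for the allylic alcohol and neither touches the vinyl iodide nor isomerises the olefin.

Step 7
Reactants: 12 (E)-3-iodo-2-methylprop-2-enal
Product: 13 (E)-1-iodo-3,3-dimethoxy-2-methylprop-1-ene
Conditions: HC(OMe)3, MeOH, pyridinium p-toluenesulfonate (cat.), 23 °C
Reagents that add atoms: trimethyl orthoformate, SMILES COC(OC)OC
Why: Mildly acid-catalysed acetalisation with the orthoformate as methoxy donor and water scavenger, which masks the aldehyde against the organometallic steps until step 14.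

Step 8
Reactants: 8 (3R,4R)-3-ethenyl-4-methylhex-5-en-2-one; 13 (E)-1-iodo-3,3-dimethoxy-2-methylprop-1-ene
Product: 16 (2E,4S,5R,6R)-5-ethenyl-1,1-dimethoxy-2,4,6-trimethylocta-2,7-dien-4-ol, via alkenyllithium 14 (not isolated), via alkenylcerium dichloride 15 (not isolated)
Conditions: t-BuLi (2 equiv per 13), Et2O, −78 °C; CeCl3, THF, −78 °C; addition of 8, −78 °C; aqueous NaHCO3
Reagents that add atoms: none
Why: Iodine–lithium exchange with retention of olefin geometry, transmetalation to the weakly basic organocerium and 1,2-addition to the enolisable ketone, with C4 set under Felkin–Anh control (branched C3 substituent anti to the incoming nucleophile, vinyl inside, hydrogen outside), which should place the arm trans to the C3a side chain as the later boat requires; the minor C4 epimer is removed by chromatography on base-washed silica.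

Step 9
Reactants: 16 (2E,4S,5R,6R)-5-ethenyl-1,1-dimethoxy-2,4,6-trimethylocta-2,7-dien-4-ol
Product: 18 (2E,4S,5R,6R)-5-ethenyl-1,1-dimethoxy-2,4,6-trimethylocta-2,7-dien-4-yl prop-2-enoate, via lithium alkoxide 17 (not isolated)
Conditions: LiN(SiMe3)2, THF, −78 °C; acryloyl chloride, −78 → −20 °C
Reagents that add atoms: acryloyl chloride, SMILES C=CC(=O)Cl
Why: O-Acylation of the preformed lithium alkoxide of a hindered tertiary allylic alcohol, in which the lithium counter-ion and the low temperature keep the 3-oxido-1,5-diene from an anionic oxy-Cope shift; C4 is not touched.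

Step 10
Reactants: 18 (2E,4S,5R,6R)-5-ethenyl-1,1-dimethoxy-2,4,6-trimethylocta-2,7-dien-4-yl prop-2-enoate
Product: 19 (5R,6S)-5-[(2R)-but-3-en-2-yl]-6-[(1E)-3,3-dimethoxy-2-methylprop-1-enyl]-6-methyl-5,6-dihydro-2H-pyran-2-one
Conditions: second-generation Grubbs catalyst (5 mol%), CH2Cl2 (5 mM), 40 °C
Reagents that add atoms: none
Why: Ring-closing metathesis, in which the ruthenium carbene formed at the C3a vinyl group closes onto the acrylate to the six-membered unsaturated lactone, whereas the other pairings would give cyclobutenes or a slower seven-membered ring, and the arm olefin, trisubstituted and attached to the quaternary C4, should stay a spectator.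

Step 11
Reactants: 19 (5R,6S)-5-[(2R)-but-3-en-2-yl]-6-[(1E)-3,3-dimethoxy-2-methylprop-1-enyl]-6-methyl-5,6-dihydro-2H-pyran-2-one; 20 2-bromobut-1-ene
Product: 24 (3R,4S,5S,6S)-5-[(2R)-but-3-en-2-yl]-4-(but-1-en-2-yl)-6-[(1E)-3,3-dimethoxy-2-methylprop-1-enyl]-3,6-dimethyloxan-2-one, via but-1-en-2-yllithium 21 (not isolated), via lithium dialkenylcuprate 22 (not isolated), via lithium enolate 23 (not isolated)
Conditions: t-BuLi (2 equiv per 20), Et2O, −78 °C; CuBr·SMe2 (0.5 equiv per 21) to give LiCu[C(=CH2)Et]2, −78 → −40 °C; addition of 19, −78 → −40 °C; then MeI, DMPU, −40 → 0 °C; aqueous NH4Cl–NH3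
Reagents that add atoms: iodomethane, SMILES IC
Why: Conjugate addition of a lithium dialkenylcuprate followed by C-methylation of the lactone enolate, in which the reagent enters C7a anti to the branched substituent on the neighbouring C3a and anti to the C4 methyl, so that C7a is set trans to C3a and cis to the arm; the C7 epimer ratio is irrelevant because C7 is flattened in step 12.

Step 12
Reactants: 24 (3R,4S,5S,6S)-5-[(2R)-but-3-en-2-yl]-4-(but-1-en-2-yl)-6-[(1E)-3,3-dimethoxy-2-methylprop-1-enyl]-3,6-dimethyloxan-2-one
Product: 27 (1R,2S,5S,6R)-5-[(2R)-but-3-en-2-yl]-6-(but-1-en-2-yl)-2-(dimethoxymethyl)-1,2,4-trimethylcyclohex-3-ene-1-carboxylic acid, via silyl ketene acetal 25 (not isolated), via silyl ester 26 (not isolated)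
Conditions: LiN(iPr)2, THF, −78 °C; Me3SiCl–Et3N, −78 → 23 °C; toluene, 105 °C; then H2O (pH 5 buffer)
Reagents that add atoms: none
Why: LiN(iPr)2 removes the C7 hydrogen of either epimer and Me3SiCl traps the enolate as the endocyclic trimethylsilyl ketene acetal, in which C7a is necessarily cis to the ring oxygen; on heating, the array C7=C(OSi)–O–C4–C5=C6 undergoes a concerted suprafacial [3,3] shift, the O–C4 bond breaking as C7–C6 forms, and water then cleaves the silyl ester. The closest known reaction type is the Ireland–Claisen rearrangement of alkenyl-substituted lactone silyl ketene acetals to cycloalkene carboxylic acids. Ring B (C3a–C4–C5–C6–C7–C7a) closes in a pericyclic mode: because C4 and C7 are tied through the C3a–C7a bond, only a boat of bicyclo[2.2.2]octane topology is possible, the axial arm on C4 folding over the ketene acetal. C7 is controlled by the C4 configuration, since the arm can reach only the face of C7 on which it stands, so the carboxyl group ends on the face of the old lactone bridge (cis to the C3a side chain) and the C7 methyl on the other. C6 is controlled by the E geometry of C5=C6 within that boat: the C6 methyl (cis to C4) is turned to the face of the C7 methyl and C1' to the face of the carboxyl group, which is the arrangement of the target. The step needs the sigmatropic path to outrun heterolysis of the tertiary allylic C4–O bond and any Cope-type shift, which the substrate secures by its single ketene acetal geometry and the pre-organised arm, helped by amine-buffered, triflate-free silylation that also spares the acetal, by a temperature near 105 °C and by ring A being still open.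

Step 13
Reactants: 27 (1R,2S,5S,6R)-5-[(2R)-but-3-en-2-yl]-6-(but-1-en-2-yl)-2-(dimethoxymethyl)-1,2,4-trimethylcyclohex-3-ene-1-carboxylic acid
Product: 28 (3R,3aS,6S,7R,7aR)-6-(dimethoxymethyl)-1-ethyl-3,4,6,7-tetramethyl-3a,6,7,7a-tetrahydro-3H-indene-7-carboxylic acid
Conditions: second-generation Grubbs catalyst (5–10 mol%), CH2Cl2, 40 °C
Reagents that add atoms: none
Why: Ring-closing metathesis of the vinyl and 1-ethylvinyl groups, held trans and diequatorial on ring B, closes the five-membered ring A with its trisubstituted C1=C2 olefin and gives the trans ring fusion already fixed at C3a and C7a; the acid, the acetal and the hindered ring B olefin are tolerated.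

Step 14
Reactants: 28 (3R,3aS,6S,7R,7aR)-6-(dimethoxymethyl)-1-ethyl-3,4,6,7-tetramethyl-3a,6,7,7a-tetrahydro-3H-indene-7-carboxylic acid
Product: 29 (3R,3aS,6S,7R,7aR)-1-ethyl-6-formyl-3,4,6,7-tetramethyl-3a,6,7,7a-tetrahydro-3H-indene-7-carboxylic acid
Conditions: 1 M HCl, THF, 23 °C
Reagents that add atoms: water, SMILES O
Why: Acid-catalysed acetal hydrolysis assisted by the neighbouring carboxyl group; C6 bears no hydrogen and cannot epimerise, and the product is expected to rest largely as its ring tautomer, the hydroxy γ-lactone, which opens again in the next step.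

Step 15
Reactants: 29 (3R,3aS,6S,7R,7aR)-1-ethyl-6-formyl-3,4,6,7-tetramethyl-3a,6,7,7a-tetrahydro-3H-indene-7-carboxylic acid
Product: 30 (3R,3aS,6R,7R,7aR)-1-ethyl-3,4,6,7-tetramethyl-6-[(1E)-2-methyl-3-oxoprop-1-enyl]-3a,6,7,7a-tetrahydro-3H-indene-7-carboxylic acid
Conditions: Ph3P=C(CH3)CHO (1.5 equiv), iPr2NEt, toluene, 100 °C
Reagents that add atoms: 2-(triphenylphosphoranylidene)propanal, SMILES CC(C=O)=P(c1ccccc1)(c1ccccc1)c1ccccc1
Why: Wittig olefination with a formyl-stabilised ylide, which reacts with the open aldehyde form (favoured as the ammonium carboxylate) and should give the E enal because the bulky C6 residue ends trans to the formyl group.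

Step 16
Reactants: 30 (3R,3aS,6R,7R,7aR)-1-ethyl-3,4,6,7-tetramethyl-6-[(1E)-2-methyl-3-oxoprop-1-enyl]-3a,6,7,7a-tetrahydro-3H-indene-7-carboxylic acid
Product: 31 zyggomphic acid B
Conditions: (EtO)2P(O)CH2Ph, KOt-Bu, THF, 0 → 23 °C; dilute HCl work-up
Reagents that add atoms: diethyl benzylphosphonate, SMILES CCOP(=O)(Cc1ccccc1)OCC
Why: Horner–Wadsworth–Emmons olefination of the enal carboxylate with the benzylphosphonate anion, whose reversible addition and syn elimination should give the E styryl olefin and complete the (1E,3E)-diene.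

Compound list
1 | (E)-but-2-en-1-ol | C/C=C/CO | starting material
2 | but-3-enoic acid | C=CCC(=O)O | starting material
3 | (E)-but-2-enyl but-3-enoate | C=CCC(=O)OC/C=C/C | intermediate
4 | boron dienolate of 3, E(O) geometry, on the (4S,5S)-1,3-bis{[3,5-bis(trifluoromethyl)phenyl]sulfonyl}-4,5-diphenyl-1,3,2-diazaborolidine | C=C/C=C(\OC/C=C/C)OB1N(S(=O)(=O)c2cc(C(F)(F)F)cc(C(F)(F)F)c2)[C@@H](c2ccccc2)[C@H](c2ccccc2)N1S(=O)(=O)c1cc(C(F)(F)F)cc(C(F)(F)F)c1 | intermediate
5 | acyloxyborane, the mixed anhydride of 6 and the same diazaborolidine | C=C[C@@H](C)[C@@H](C=C)C(=O)OB1N(S(=O)(=O)c2cc(C(F)(F)F)cc(C(F)(F)F)c2)[C@@H](c2ccccc2)[C@H](c2ccccc2)N1S(=O)(=O)c1cc(C(F)(F)F)cc(C(F)(F)F)c1 | intermediate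
6 | (2R,3R)-2-ethenyl-3-methylpent-4-enoic acid | C=C[C@@H](C)[C@@H](C=C)C(=O)O | intermediate
7 | (2R,3R)-2-ethenyl-N-methoxy-N,3-dimethylpent-4-enamide | C=C[C@@H](C)[C@@H](C=C)C(=O)N(C)OC | intermediate
8 | (3R,4R)-3-ethenyl-4-methylhex-5-en-2-one | C=C[C@@H](C)[C@@H](C=C)C(C)=O | intermediate
9 | prop-2-yn-1-ol (propargyl alcohol) | C#CCO | starting material
10 | alkenylalane, dimethylaluminium (E)-3-(dimethylalumanyl)-2-methylprop-2-en-1-olate | C[Al](C)/C=C(\C)CO[Al](C)C | intermediate
11 | (E)-3-iodo-2-methylprop-2-en-1-ol | I/C=C(\C)CO | intermediate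
12 | (E)-3-iodo-2-methylprop-2-enal | I/C=C(\C)C=O | intermediate
13 | (E)-1-iodo-3,3-dimethoxy-2-methylprop-1-ene | I/C=C(\C)C(OC)OC | intermediate
14 | [(E)-3,3-dimethoxy-2-methylprop-1-enyl]lithium | [Li]/C=C(\C)C(OC)OC | intermediate
15 | dichloro[(E)-3,3-dimethoxy-2-methylprop-1-enyl]cerium | Cl[Ce](Cl)/C=C(\C)C(OC)OC | intermediate
16 | (2E,4S,5R,6R)-5-ethenyl-1,1-dimethoxy-2,4,6-trimethylocta-2,7-dien-4-ol (octane C4, C5, C6 are C4, C3a, C3 of the target) | C=C[C@@H](C)[C@@H](C=C)[C@](C)(O)/C=C(\C)C(OC)OC | intermediate
17 | lithium alkoxide of 16 | C=C[C@@H](C)[C@@H](C=C)[C@](C)(O[Li])/C=C(\C)C(OC)OC | intermediate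
18 | (2E,4S,5R,6R)-5-ethenyl-1,1-dimethoxy-2,4,6-trimethylocta-2,7-dien-4-yl prop-2-enoate | C=C[C@@H](C)[C@@H](C=C)[C@](C)(OC(=O)C=C)/C=C(\C)C(OC)OC | intermediate
19 | (5R,6S)-5-[(2R)-but-3-en-2-yl]-6-[(1E)-3,3-dimethoxy-2-methylprop-1-enyl]-6-methyl-5,6-dihydro-2H-pyran-2-one (arm on C4 trans to the C3a side chain) | C=C[C@@H](C)[C@@H]1[C@@](C)(/C=C(\C)C(OC)OC)OC(=O)C=C1 | intermediate
20 | 2-bromobut-1-ene | C=C(Br)CC | starting material
21 | but-1-en-2-yllithium | [Li]C(=C)CC | intermediate
22 | lithium di(but-1-en-2-yl)cuprate | [Li+].C=C(CC)[Cu-]C(=C)CC | intermediate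
23 | lithium enolate of the conjugate adduct (C7a set, C7 trigonal) | C=C[C@@H](C)[C@@H]1[C@@](C)(/C=C(\C)C(OC)OC)OC(O[Li])=C[C@H]1C(=C)CC | intermediate
24 | (3R,4S,5S,6S)-5-[(2R)-but-3-en-2-yl]-4-(but-1-en-2-yl)-6-[(1E)-3,3-dimethoxy-2-methylprop-1-enyl]-3,6-dimethyloxan-2-one (δ-lactone precursor; arm cis to the C7a substituent, trans to the C3a substituent) | C=C[C@@H](C)[C@@H]1[C@@](C)(/C=C(\C)C(OC)OC)OC(=O)[C@H](C)[C@H]1C(=C)CC | intermediate
25 | trimethylsilyl ketene acetal of 24 (endocyclic, C7 trigonal) | C=C[C@@H](C)[C@@H]1[C@@](C)(/C=C(\C)C(OC)OC)OC(O[Si](C)(C)C)=C(C)[C@H]1C(=C)CC | intermediate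
26 | trimethylsilyl ester of 27 | C=C[C@@H](C)[C@@H]1C(C)=C[C@](C)(C(OC)OC)[C@](C)(C(=O)O[Si](C)(C)C)[C@H]1C(=C)CC | intermediate
27 | (1R,2S,5S,6R)-5-[(2R)-but-3-en-2-yl]-6-(but-1-en-2-yl)-2-(dimethoxymethyl)-1,2,4-trimethylcyclohex-3-ene-1-carboxylic acid (ring B acid; C6 methyl, C7 methyl and the C7a substituent on one face, C1', carboxyl and the C3a substituent on the other) | C=C[C@@H](C)[C@@H]1C(C)=C[C@](C)(C(OC)OC)[C@](C)(C(=O)O)[C@H]1C(=C)CC | intermediate
28 | (3R,3aS,6S,7R,7aR)-6-(dimethoxymethyl)-1-ethyl-3,4,6,7-tetramethyl-3a,6,7,7a-tetrahydro-3H-indene-7-carboxylic acid | CCC1=C[C@@H](C)[C@@H]2C(C)=C[C@](C)(C(OC)OC)[C@](C)(C(=O)O)[C@@H]12 | intermediate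
29 | (3R,3aS,6S,7R,7aR)-1-ethyl-6-formyl-3,4,6,7-tetramethyl-3a,6,7,7a-tetrahydro-3H-indene-7-carboxylic acid (in equilibrium with its hydroxy γ-lactone tautomer) | CCC1=C[C@@H](C)[C@@H]2C(C)=C[C@](C)(C=O)[C@](C)(C(=O)O)[C@@H]12 | intermediate
30 | (3R,3aS,6R,7R,7aR)-1-ethyl-3,4,6,7-tetramethyl-6-[(1E)-2-methyl-3-oxoprop-1-enyl]-3a,6,7,7a-tetrahydro-3H-indene-7-carboxylic acid (the C6 descriptor changes with the ranking of the substituents, not with the geometry) | CCC1=C[C@@H](C)[C@@H]2C(C)=C[C@](C)(/C=C(\C)C=O)[C@](C)(C(=O)O)[C@@H]12 | intermediate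
31 | zyggomphic acid B, (3R,3aS,6S,7R,7aR)-1-ethyl-3,4,6,7-tetramethyl-6-[(1E,3E)-2-methyl-4-phenylbuta-1,3-dienyl]-3a,6,7,7a-tetrahydro-3H-indene-7-carboxylic acid | CCC1=C[C@@H](C)[C@@H]2C(C)=C[C@](C)(/C=C(C)/C=C/c3ccccc3)[C@](C)(C(=O)O)[C@@H]12 | target

Total step count: 16
Longest linear sequence: 13 steps (steps 1–4 and 8–16); steps 5–7 make the arm that joins in step 8.

Steps most likely to fail

Step 12. The crowded boat may fail to join the two fully substituted carbons C6 and C7 fast enough, so that heterolysis of the tertiary allylic C4–O bond and elimination consume the ketene acetal. The fallback lowers the steric load of the sigmatropic step and makes C7 quaternary afterwards. It sets out from 19: the cuprate addition of step 11 is quenched with aqueous NH4Cl in place of MeI, which gives the lactone lacking the C7 methyl F1. Enolisation and silylation as in step 12 give the trisubstituted silyl ketene acetal F2, which should rearrange through the same boat to the silyl ester F3 and, after hydrolysis, to the acid with C6 quaternary and C7 still bearing hydrogen F4. The dianion of this acid (LiN(iPr)2, two equivalents, THF–DMPU) is then methylated with MeI, expected on the face away from the dimethoxymethyl group on C6, although that facial preference is the uncertain point of this detour. The route is rejoined at 27.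

Step 8. The facial preference of the carbonyl addition may be low or reversed (the vinyl group on C3a taking the anti position in place of the branched C3 group), and the acidic α-hydrogen may be lost by enolisation. The fallback exchanges the order in which the two carbon groups reach C4. It sets out from 7, which is treated with alkenyllithium 14 to give the enone F5; MeMgBr with CeCl3 is then added at −78 °C. The methyl group now enters the face that the arm took before, so the same intrinsic bias delivers the other C4 epimer, and the route is rejoined at 16.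

Step 15. The neopentyl aldehyde, largely masked as its lactol, may react so slowly with the stabilised ylide that the freely exposed product enal is homologated a second time. The fallback uses a phosphonate carbanion whose product cannot react further. It sets out from 29, which is treated with triethyl 2-phosphonopropionate and NaH (THF, 60 °C; the basic medium opens the lactol to the carboxylate aldehyde) to give the ethyl (E)-enoate acid F6. Reduction with iBu2AlH (CH2Cl2, −78 °C) gives the allylic alcohol acid F7, and MnO2 oxidises it to the enal, rejoining the route at 30.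

Further compounds
F1 | step 12 | lactone 24 lacking the C7 methyl (C7 is CH2) | C=C[C@@H](C)[C@@H]1[C@@](C)(/C=C(\C)C(OC)OC)OC(=O)C[C@H]1C(=C)CC
F2 | step 12 | trimethylsilyl ketene acetal of F1 | C=C[C@@H](C)[C@@H]1[C@@](C)(/C=C(\C)C(OC)OC)OC(O[Si](C)(C)C)=C[C@H]1C(=C)CC
F3 | step 12 | trimethylsilyl ester of F4 | C=C[C@@H](C)[C@@H]1C(C)=C[C@](C)(C(OC)OC)[C@H](C(=O)O[Si](C)(C)C)[C@H]1C(=C)CC
F4 | step 12 | acid 27 lacking the C7 methyl (C7 bears hydrogen) | C=C[C@@H](C)[C@@H]1C(C)=C[C@](C)(C(OC)OC)[C@H](C(=O)O)[C@H]1C(=C)CC
F5 | step 8 | (2E,5R,6R)-5-ethenyl-1,1-dimethoxy-2,6-dimethylocta-2,7-dien-4-one | C=C[C@@H](C)[C@@H](C=C)C(=O)/C=C(\C)C(OC)OC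
F6 | step 15 | ethyl (E)-enoate acid, the 6-[(1E)-3-ethoxy-2-methyl-3-oxoprop-1-enyl] analogue of 30 | CCC1=C[C@@H](C)[C@@H]2C(C)=C[C@](C)(/C=C(\C)C(=O)OCC)[C@](C)(C(=O)O)[C@@H]12
F7 | step 15 | allylic alcohol acid, the 6-[(1E)-3-hydroxy-2-methylprop-1-enyl] analogue of 30 | CCC1=C[C@@H](C)[C@@H]2C(C)=C[C@](C)(/C=C(\C)CO)[C@](C)(C(=O)O)[C@@H]12
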